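**Retrosynthetic overview**
- Furan ring (last): the C-2–O bond is cut back to a ring-B hydroxy-p-quinone isoflavone, an isomer of the target, which comes from a 2',4',5'-trimethoxyphenyl isoflavone by oxidative demethylation.
- Dimethylpyran ring: dehydrogenative cyclisation of the 8-prenyl arm onto 7-OH of a symmetric 6,8-diprenyl-5,7-dihydroxyisoflavone.
- Pyranone ring C (first): one-carbon closure of a symmetric 3,5-diprenyl-2,4,6-trihydroxydeoxybenzoin, made by C-prenylation of the Hoesch ketone from phloroglucinol.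
- Ring order: ring C, then the pyran, then the furan.

Assumption: Euchretin G has no stereocentre and no stereogenic double bond, so it is one achiral compound; nitrile 2 is taken as a catalogue chemical. Isoflavone numbering is used throughout (C-2 to C-8, primes for ring B).

**Step 1**
Reactants: 1 phloroglucinol; 2 2-(2,4,5-trimethoxyphenyl)acetonitrile
Product: 4 1-(2,4,6-trihydroxyphenyl)-2-(2,4,5-trimethoxyphenyl)ethan-1-one, via ketiminium chloride 3 (not isolated)
Conditions: HCl (g), ZnCl2 (0.2 equiv), dry Et2O, 0 °C, 24 h; then H2O, 100 °C, 1 h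
Reagents that add atoms: water, O
Why: Hoesch acylation, in which the HCl-activated nitrile attacks the very electron-rich, threefold-symmetric phloroglucinol once (the precipitated ketiminium salt resists a second acylation) and hydrolysis gives the ketone; no stereocentre is formed.

**Step 2**
Reactants: 4 1-(2,4,6-trihydroxyphenyl)-2-(2,4,5-trimethoxyphenyl)ethan-1-one
Product: 6 1-[2,4,6-trihydroxy-3,5-bis(3-methylbut-2-en-1-yl)phenyl]-2-(2,4,5-trimethoxyphenyl)ethan-1-one, via monoprenyl ketone 5 (not isolated)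
Conditions: prenyl bromide (2.1 equiv), KOH (10% aq, 3 equiv), 0 °C, 1 h; then 1 M HCl
Reagents that add atoms: prenyl bromide (1-bromo-3-methylbut-2-ene), CC(C)=CCBr
Why: Base-mediated double C-prenylation of an acylphloroglucinol, whose phenoxide reacts in water as a carbon nucleophile at its two equivalent free ring positions (deoxyhumulone-type alkylation), and keeping the arene symmetric removes any regiochemical choice from the later ring-C closure.

**Step 3**
Reactants: 6 1-[2,4,6-trihydroxy-3,5-bis(3-methylbut-2-en-1-yl)phenyl]-2-(2,4,5-trimethoxyphenyl)ethan-1-one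
Product: 8 5,7-dihydroxy-6,8-bis(3-methylbut-2-en-1-yl)-3-(2,4,5-trimethoxyphenyl)-4H-chromen-4-one, via enaminone 7 (not isolated)
Conditions: DMF-DMA (2.5 equiv), THF, 65 °C, 3 h
Reagents that add atoms: N,N-dimethylformamide dimethyl acetal (DMF-DMA), COC(OC)N(C)C
Why: Deoxybenzoin-to-isoflavone annulation (enaminone formation at the benzylic CH2, attack of an ortho hydroxyl, loss of dimethylamine), which gives one chromone because both ortho hydroxyls are equivalent, while the hydroxyl between the two prenyl groups is too hindered to be O-methylated by the acetal.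

**Step 4**
Reactants: 8 5,7-dihydroxy-6,8-bis(3-methylbut-2-en-1-yl)-3-(2,4,5-trimethoxyphenyl)-4H-chromen-4-one
Product: 10 5-hydroxy-8,8-dimethyl-6-(3-methylbut-2-en-1-yl)-3-(2,4,5-trimethoxyphenyl)-4H,8H-pyrano[2,3-h]chromen-4-one, via ortho-quinone methide 9 (not isolated)
Conditions: DDQ (1.05 equiv), dry 1,4-dioxane, 80 °C, 1 h
Reagents that add atoms: none
Why: DDQ cyclodehydrogenation of an o-prenylphenol (hydride abstraction to the o-quinone methide, then oxa-6π electrocyclisation), the laboratory counterpart of the presumed biosynthetic pyran closure, in which only the free 7-OH can take part because 5-OH is hydrogen-bonded to the C-4 carbonyl; closure through the 8-prenyl arm, whose quinone methide keeps the γ-pyrone intact, gives the angular ring, and the linear isomer from the 6-prenyl arm is the expected by-product to be separated, since both closure modes are known in the osajin/pomiferin series.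

**Step 5**
Reactants: 10 5-hydroxy-8,8-dimethyl-6-(3-methylbut-2-en-1-yl)-3-(2,4,5-trimethoxyphenyl)-4H,8H-pyrano[2,3-h]chromen-4-one
Product: 11 2-[5-hydroxy-8,8-dimethyl-6-(3-methylbut-2-en-1-yl)-4-oxo-4H,8H-pyrano[2,3-h]chromen-3-yl]-5-methoxycyclohexa-2,5-diene-1,4-dione
Conditions: (NH4)2Ce(NO3)6 (2.2 equiv), MeCN/H2O 3:1, −10 °C to 0 °C, 10 min
Reagents that add atoms: water, O
Why: Oxidative demethylation of a 1,4-dimethoxyarene to the p-quinone, in which the 2,4,5-trimethoxyphenyl ring is oxidised much faster than the acyl-deactivated, chelated ring A, giving an isoflavone methoxy-p-quinone of a type known as stable natural products.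

**Step 6**
Reactants: 11 2-[5-hydroxy-8,8-dimethyl-6-(3-methylbut-2-en-1-yl)-4-oxo-4H,8H-pyrano[2,3-h]chromen-3-yl]-5-methoxycyclohexa-2,5-diene-1,4-dione
Product: 13 Euchretin G, via hydroxyquinone 12 (not isolated)
Conditions: Na2CO3 (0.5 M aq)/THF 1:1, degassed, argon, 0 °C to rt, 1 h; then 1 M HCl to pH 3
Reagents that add atoms: water, O
Why: Proposed new method: alkaline demethoxylation of the methoxy-p-quinone (addition–elimination, well known for 2-methoxy-1,4-benzoquinones) frees the hydroxyquinone, whose O-2' adds to C-2 (activated both as the β-carbon of the chromone and as the terminus of the quinone dienone), and a prototropic shift of H-2 aromatises ring B to the catechol; this redox-neutral isomerisation mirrors the presumed biosynthetic oxidation of a 2'-hydroxyisoflavone, its closest known relatives are the DDQ oxidative cyclisation of 2'-hydroxyisoflavones to coumaronochromones and quinone-based coumestan ring closures, and no stereocentre is formed.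

**Compound list**
1 | phloroglucinol (benzene-1,3,5-triol) | Oc1cc(O)cc(O)c1 | starting material
2 | 2-(2,4,5-trimethoxyphenyl)acetonitrile | COc1cc(OC)c(OC)cc1CC#N | starting material
3 | 1-(2,4,6-trihydroxyphenyl)-2-(2,4,5-trimethoxyphenyl)ethan-1-iminium chloride | COc1cc(OC)c(OC)cc1CC(=[NH2+])c1c(O)cc(O)cc1O.[Cl-] | intermediate
4 | 1-(2,4,6-trihydroxyphenyl)-2-(2,4,5-trimethoxyphenyl)ethan-1-one | COc1cc(OC)c(OC)cc1CC(=O)c1c(O)cc(O)cc1O | intermediate
5 | 1-[2,4,6-trihydroxy-3-(3-methylbut-2-en-1-yl)phenyl]-2-(2,4,5-trimethoxyphenyl)ethan-1-one | COc1cc(OC)c(OC)cc1CC(=O)c1c(O)cc(O)c(CC=C(C)C)c1O | intermediate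
6 | 1-[2,4,6-trihydroxy-3,5-bis(3-methylbut-2-en-1-yl)phenyl]-2-(2,4,5-trimethoxyphenyl)ethan-1-one | COc1cc(OC)c(OC)cc1CC(=O)c1c(O)c(CC=C(C)C)c(O)c(CC=C(C)C)c1O | intermediate
7 | (E)-3-(dimethylamino)-1-[2,4,6-trihydroxy-3,5-bis(3-methylbut-2-en-1-yl)phenyl]-2-(2,4,5-trimethoxyphenyl)prop-2-en-1-one (drawn E; the geometry is lost on cyclisation) | CN(C)/C=C(\c1cc(OC)c(OC)cc1OC)C(=O)c1c(O)c(CC=C(C)C)c(O)c(CC=C(C)C)c1O | intermediate
8 | 5,7-dihydroxy-6,8-bis(3-methylbut-2-en-1-yl)-3-(2,4,5-trimethoxyphenyl)-4H-chromen-4-one | COc1cc(OC)c(OC)cc1-c1coc2c(CC=C(C)C)c(O)c(CC=C(C)C)c(O)c2c1=O | intermediate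
9 | 5-hydroxy-8-[(Z)-3-methylbut-2-en-1-ylidene]-6-(3-methylbut-2-en-1-yl)-3-(2,4,5-trimethoxyphenyl)chromene-4,7(8H)-dione (Z as needed for ring closure) | COc1cc(OC)c(OC)cc1C1=COC2=C(C1=O)C(O)=C(CC=C(C)C)C(=O)/C2=C\C=C(C)C | intermediate
10 | 5-hydroxy-8,8-dimethyl-6-(3-methylbut-2-en-1-yl)-3-(2,4,5-trimethoxyphenyl)-4H,8H-pyrano[2,3-h]chromen-4-one | COc1cc(OC)c(OC)cc1-c1coc2c3C=CC(C)(C)Oc3c(CC=C(C)C)c(O)c2c1=O | intermediate
11 | 2-[5-hydroxy-8,8-dimethyl-6-(3-methylbut-2-en-1-yl)-4-oxo-4H,8H-pyrano[2,3-h]chromen-3-yl]-5-methoxycyclohexa-2,5-diene-1,4-dione | COC1=CC(=O)C(=CC1=O)c1coc2c3C=CC(C)(C)Oc3c(CC=C(C)C)c(O)c2c1=O | intermediate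
12 | 2-hydroxy-5-[5-hydroxy-8,8-dimethyl-6-(3-methylbut-2-en-1-yl)-4-oxo-4H,8H-pyrano[2,3-h]chromen-3-yl]cyclohexa-2,5-diene-1,4-dione | OC1=CC(=O)C(=CC1=O)c1coc2c3C=CC(C)(C)Oc3c(CC=C(C)C)c(O)c2c1=O | intermediate
13 | Euchretin G: coumaronochromone (isoflavone with O bridging C-2 and C-2') carrying 4',5'-dihydroxy on ring B, 5-OH, 6-prenyl and a 2,2-dimethyl-2H-pyran fused at O-7/C-8; achiral | CC(C)=CCc1c2c(c3oc4oc5cc(O)c(O)cc5c4c(=O)c3c1O)C=CC(C)(C)O2 | target

**Totals**
Total step count: 6. Longest linear sequence: 6 steps (1 and 2 to 13).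

**Steps most likely to fail, with fallbacks**

Step 4 (regiochemistry of the pyran closure). If DDQ closes mainly through the 6-prenyl arm, the pyran and the prenyl group are installed one after the other with positional control. This fallback sets out from 4 and comes back to the route at 10. Ketone 4 is closed with DMF-DMA (THF, 65 °C) through (E)-3-(dimethylamino)-1-(2,4,6-trihydroxyphenyl)-2-(2,4,5-trimethoxyphenyl)prop-2-en-1-one F1 to 5,7-dihydroxy-3-(2,4,5-trimethoxyphenyl)-4H-chromen-4-one F2. The free 7-OH is alkylated with 3-chloro-3-methylbut-1-yne (K2CO3, KI, CuI cat., acetone, reflux) to 5-hydroxy-7-[(2-methylbut-3-yn-2-yl)oxy]-3-(2,4,5-trimethoxyphenyl)-4H-chromen-4-one F3. Heating in N,N-diethylaniline at 190 °C (aryl propargyl ether Claisen rearrangement, 1,5-hydrogen shift, oxa-6π closure, directed to C-8 as in acronycine-type annulations) gives 5-hydroxy-8,8-dimethyl-3-(2,4,5-trimethoxyphenyl)-4H,8H-pyrano[2,3-h]chromen-4-one F4. The chelated 5-OH is then alkylated with the same chloride (DBU, CuCl2 cat., MeCN) to 8,8-dimethyl-5-[(2-methylbut-3-yn-2-yl)oxy]-3-(2,4,5-trimethoxyphenyl)-4H,8H-pyrano[2,3-h]chromen-4-one F5. Semihydrogenation (H2, Pd/CaCO3 poisoned with Pb(OAc)2, quinoline, EtOAc) gives 8,8-dimethyl-5-[(2-methylbut-3-en-2-yl)oxy]-3-(2,4,5-trimethoxyphenyl)-4H,8H-pyrano[2,3-h]chromen-4-one F6. Claisen rearrangement in toluene at 110 °C moves the allyl unit to C-6, the only free ortho position, and gives 10.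

Step 6 (methoxyquinone to target). Hydroxide may attack C-2 of the chromone or the free quinone position instead of C-4'. The fallback uses no external nucleophile and removes the methyl group oxidatively at the end; it sets out from 11 and comes back at 13. Quinone 11 is treated with Sc(OTf)3 (10 mol%, CH2Cl2, 0 °C) so that the quinone carbonyl oxygen O-2' closes onto C-2 and ring B aromatises, as in Lewis-acid-promoted alkoxyquinone–alkene benzofuran annulations. This gives the 4'-O-methyl ether of Euchretin G (5'-hydroxy-4'-methoxy coumaronochromone) F8. IBX (DMF, rt) oxidises the guaiacol unit with loss of methanol to the 4',5'-ortho-quinone of Euchretin G F9, and aqueous Na2S2O4 reduces it to 13.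

Step 5 (chemoselectivity of the cerium oxidation). If the chromene or ring A of 10 is attacked, the two oxidations are run in the opposite order so that no chromene is present during the cerium step; this fallback sets out from 8 and comes back at 11. Isoflavone 8 is oxidised with (NH4)2Ce(NO3)6 (MeCN/H2O, 0 °C) to 2-[5,7-dihydroxy-6,8-bis(3-methylbut-2-en-1-yl)-4-oxo-4H-chromen-3-yl]-5-methoxycyclohexa-2,5-diene-1,4-dione F7. Its quinone ring is inert to DDQ, so DDQ (dioxane, 80 °C) then closes the pyran ring as in step 4 and gives 11.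

**Further compounds**
F1 | step 4 | (E)-3-(dimethylamino)-1-(2,4,6-trihydroxyphenyl)-2-(2,4,5-trimethoxyphenyl)prop-2-en-1-one | CN(C)/C=C(\c1cc(OC)c(OC)cc1OC)C(=O)c1c(O)cc(O)cc1O
F2 | step 4 | 5,7-dihydroxy-3-(2,4,5-trimethoxyphenyl)-4H-chromen-4-one | COc1cc(OC)c(OC)cc1-c1coc2cc(O)cc(O)c2c1=O
F3 | step 4 | 5-hydroxy-7-[(2-methylbut-3-yn-2-yl)oxy]-3-(2,4,5-trimethoxyphenyl)-4H-chromen-4-one | COc1cc(OC)c(OC)cc1-c1coc2cc(OC(C)(C)C#C)cc(O)c2c1=O
F4 | step 4 | 5-hydroxy-8,8-dimethyl-3-(2,4,5-trimethoxyphenyl)-4H,8H-pyrano[2,3-h]chromen-4-one | COc1cc(OC)c(OC)cc1-c1coc2c3C=CC(C)(C)Oc3cc(O)c2c1=O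
F5 | step 4 | 8,8-dimethyl-5-[(2-methylbut-3-yn-2-yl)oxy]-3-(2,4,5-trimethoxyphenyl)-4H,8H-pyrano[2,3-h]chromen-4-one | COc1cc(OC)c(OC)cc1-c1coc2c3C=CC(C)(C)Oc3cc(OC(C)(C)C#C)c2c1=O
F6 | step 4 | 8,8-dimethyl-5-[(2-methylbut-3-en-2-yl)oxy]-3-(2,4,5-trimethoxyphenyl)-4H,8H-pyrano[2,3-h]chromen-4-one | COc1cc(OC)c(OC)cc1-c1coc2c3C=CC(C)(C)Oc3cc(OC(C)(C)C=C)c2c1=O
F7 | step 5 | 2-[5,7-dihydroxy-6,8-bis(3-methylbut-2-en-1-yl)-4-oxo-4H-chromen-3-yl]-5-methoxycyclohexa-2,5-diene-1,4-dione | COC1=CC(=O)C(=CC1=O)c1coc2c(CC=C(C)C)c(O)c(CC=C(C)C)c(O)c2c1=O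
F8 | step 6 | 4'-O-methyl ether of Euchretin G (5'-hydroxy-4'-methoxy coumaronochromone) | CC(C)=CCc1c2c(c3oc4oc5cc(OC)c(O)cc5c4c(=O)c3c1O)C=CC(C)(C)O2
F9 | step 6 | 4',5'-ortho-quinone of Euchretin G | CC(C)=CCC1=C2OC(C)(C)C=CC2=C3OC4=C(C(=O)C3=C1O)C1=CC(=O)C(=O)C=C1O4
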